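The trione ring C1–C2–C3–C4–C5–C9 (C1 side-chain bridgehead, C5 prenyl bridgehead, C9 bridging ketone) is cut at its two opposite bonds, C9–C5 and C1–C2. What remains is one open chain: a ketene-level C1–C9 unit tied by C8–C7–C6 to an acetoacetate-level C5–C4–C3–C2 unit. In step 12, LiN(iPr)2 turns aryl ester 18 into a ketene and a dienolate; attack of C5 on the ketene closes ring A, and the C1 enolate so released closes the trione ring on the C2 ester. The C7 stereocentre (Evans alkylation) is meant to control both bridgeheads; the side-chain stereocentre comes from (R)-limonene oxide by C–C cleavage.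

Key step: step 12

Remarks on the chemistry:
- Numbering used throughout: C1 bridgehead with the C10 side chain, C2/C4 diketone carbons, C3 acylated carbon, C5 prenyl bridgehead, C6 CMe2, C7 CH(prenyl), C8 CH2, C9 bridging ketone. Ring A is C1–C8–C7–C6–C5–C9; ring B is C1–C2–C3–C4–C5–C9.
- The target is one enol tautomer of a 2-aroyl-1,3-diketone; the tautomers equilibrate, so step 15 delivers it.
- Compounds 15–18 are carried as C5 epimers (18 also as C1 epimers). Both centres become trigonal in step 12, so the mixtures converge.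
- Commercial (+)-limonene oxide is taken as the (4R) cis/trans mixture.

Step 1
Reactants: 1 (4R)-limonene 1,2-oxide
Product: 3 (3R)-6-oxo-3-(prop-1-en-2-yl)heptanal, via limonene-1,2-diol 2 (not isolated)
Conditions: HIO4·2H2O, THF/H2O, 0 °C to rt
Reagents that add atoms: water, O
Why: Epoxide hydrolysis followed by Malaprade glycol cleavage should open the ring between C1 and C2 and leave the C4 stereocentre untouched.

Step 2
Reactants: 3 (3R)-6-oxo-3-(prop-1-en-2-yl)heptanal
Product: 5 (4R)-1-methoxy-7-methyl-4-(prop-1-en-2-yl)octa-1,7-diene (E/Z mixture), via keto enol ether 4 (not isolated)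
Conditions: Ph3P=CHOMe (1.05 equiv, from the phosphonium chloride and KN(SiMe3)2), THF, −78 to 0 °C; then Ph3P=CH2 (2.5 equiv, from the phosphonium bromide and KN(SiMe3)2), 0 °C to rt
Reagents that add atoms: (methoxymethyl)triphenylphosphonium chloride, COC[P+](c1ccccc1)(c1ccccc1)c1ccccc1.[Cl-]; methyltriphenylphosphonium bromide, C[P+](c1ccccc1)(c1ccccc1)c1ccccc1.[Br-]
Why: Sequential Wittig olefination, in which the aldehyde should react with the first ylide at low temperature before the ketone is methylenated by the second; the stereocentre is not enolisable.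

Step 3
Reactants: 5 (4R)-1-methoxy-7-methyl-4-(prop-1-en-2-yl)octa-1,7-diene
Product: 7 (4R)-7-methyl-4-(prop-1-en-2-yl)oct-7-enoic acid, via aldehyde 6 (not isolated)
Conditions: CrO3, H2SO4 (aq), acetone, 0 °C, short contact time
Reagents that add atoms: water, O
Why: Aqueous acid should hydrolyse the enol ether to the homologated aldehyde, which Jones oxidation takes on to the acid; isolated 1,1-disubstituted alkenes are expected to survive brief exposure at 0 °C.

Step 4
Reactants: 7 (4R)-7-methyl-4-(prop-1-en-2-yl)oct-7-enoic acid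
Product: 8 2,6-dimethylphenyl (4R)-7-methyl-4-(prop-1-en-2-yl)oct-7-enoate
Conditions: 2,6-dimethylphenol, DCC, DMAP (cat.), CH2Cl2, 0 °C to rt
Reagents that add atoms: 2,6-dimethylphenol, Cc1cccc(C)c1O
Why: Steglich esterification should install the aryloxy leaving group needed later for ketene formation.

Step 5
Reactants: 9 3,3-dimethylglutaric anhydride; 10 (S)-4-benzyl-1,3-oxazolidin-2-one
Product: 11 5-[(4S)-4-benzyl-2-oxo-1,3-oxazolidin-3-yl]-3,3-dimethyl-5-oxopentanoic acid
Conditions: 10, n-BuLi, THF, −78 °C; then 9, −78 to 0 °C; aq. HCl work-up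
Reagents that add atoms: none
Why: N-Acylation of the lithiated oxazolidinone by the symmetrical cyclic anhydride should give the imide acid with the two ends of the glutarate differentiated.

Step 6
Reactants: 11 5-[(4S)-4-benzyl-2-oxo-1,3-oxazolidin-3-yl]-3,3-dimethyl-5-oxopentanoic acid
Product: 13 methyl 7-[(4S)-4-benzyl-2-oxo-1,3-oxazolidin-3-yl]-5,5-dimethyl-3,7-dioxoheptanoate, via acyl imidazolide 12 (not isolated)
Conditions: CDI, THF, rt; then KO2CCH2CO2Me, MgCl2, Et3N, MeCN, rt to 40 °C; aq. HCl work-up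
Reagents that add atoms: potassium methyl malonate, COC(=O)CC(=O)[O-].[K+]
Why: Masamune–Brooks homologation (decarboxylative Claisen condensation of a magnesium malonate with an acyl imidazolide) should add C3 and C2 under conditions that the imide tolerates.

Step 7
Reactants: 13 methyl 7-[(4S)-4-benzyl-2-oxo-1,3-oxazolidin-3-yl]-5,5-dimethyl-3,7-dioxoheptanoate
Product: 14 methyl (2E)-7-[(4S)-4-benzyl-2-oxo-1,3-oxazolidin-3-yl]-3-methoxy-5,5-dimethyl-7-oxohept-2-enoate
Conditions: HC(OMe)3, MeOH, H2SO4 (cat.), rt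
Reagents that add atoms: trimethyl orthoformate, COC(OC)OC; methanol, CO
Why: Acid-catalysed ketalisation and loss of methanol should give the conjugated (E)-3-methoxy-enoate (methoxy trans to the ester), which masks the β-keto ester and places C5 cis to the ester carbonyl.

Step 8
Reactants: 14 methyl (2E)-7-[(4S)-4-benzyl-2-oxo-1,3-oxazolidin-3-yl]-3-methoxy-5,5-dimethyl-7-oxohept-2-enoate
Product: 15 methyl (2E,6S)-7-[(4S)-4-benzyl-2-oxo-1,3-oxazolidin-3-yl]-3-methoxy-5,5-dimethyl-4,6-bis(3-methylbut-2-en-1-yl)-7-oxohept-2-enoate (both C4 epimers)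
Conditions: LiN(iPr)2 (2.3 equiv), THF, −78 to −40 °C; prenyl bromide (2.6 equiv), −78 to −15 °C
Reagents that add atoms: prenyl bromide, CC(C)=CCBr
Why: Evans asymmetric alkylation of the chelated Z-enolate anti to the benzyl group should set C7 (6S here, R in the target), while the γ-carbanion of the (E)-3-methoxy-enoate, formed cis to the ester carbonyl as known for (E)-3-alkoxybut-2-enoates, is prenylated at C5 without control, which does not matter.

Step 9
Reactants: 15 methyl (2E,6S)-7-[(4S)-4-benzyl-2-oxo-1,3-oxazolidin-3-yl]-3-methoxy-5,5-dimethyl-4,6-bis(3-methylbut-2-en-1-yl)-7-oxohept-2-enoate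
Product: 16 methyl (2E,6S)-7-hydroxy-3-methoxy-5,5-dimethyl-4,6-bis(3-methylbut-2-en-1-yl)hept-2-enoate (both C4 epimers)
Conditions: LiBH4, MeOH (1.1 equiv), THF, 0 °C
Reagents that add atoms: none
Why: Reductive cleavage of the N-acyl oxazolidinone at the exocyclic carbonyl should give the primary alcohol and return the auxiliary; the push-pull enoate ester is reduced much more slowly and C7 is not touched.

Step 10
Reactants: 16 methyl (2E,6S)-7-hydroxy-3-methoxy-5,5-dimethyl-4,6-bis(3-methylbut-2-en-1-yl)hept-2-enoate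
Product: 17 methyl (2E,6S)-3-methoxy-5,5-dimethyl-4,6-bis(3-methylbut-2-en-1-yl)-7-{[(trifluoromethyl)sulfonyl]oxy}hept-2-enoate
Conditions: Tf2O, 2,6-lutidine, CH2Cl2, −78 °C; cold filtration through silica, used at once
Reagents that add atoms: triflic anhydride, O=S(=O)(OS(=O)(=O)C(F)(F)F)C(F)(F)F
Why: O-Sulfonylation of the primary alcohol; a triflate is chosen because C8 is a β-branched, neopentyl-like carbon that needs the best leaving group for the next step.

Step 11
Reactants: 8 2,6-dimethylphenyl (4R)-7-methyl-4-(prop-1-en-2-yl)oct-7-enoate; 17 methyl (2E,6S)-3-methoxy-5,5-dimethyl-4,6-bis(3-methylbut-2-en-1-yl)-7-{[(trifluoromethyl)sulfonyl]oxy}hept-2-enoate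
Product: 18 1-(2,6-dimethylphenyl) 9-methyl (4R,7E)-7-methoxy-5,5-dimethyl-4,6-bis(3-methylbut-2-en-1-yl)-2-[(2R)-5-methyl-2-(prop-1-en-2-yl)hex-5-en-1-yl]non-7-enedioate (epimers at C2 and C6 of the chain, i.e. C1 and C5 of the core)
Conditions: 8, LiN(iPr)2 (1.05 equiv), THF, −78 °C; then 17, DMPU, −78 to −45 °C
Reagents that add atoms: none
Why: SN2 alkylation of the lithium ester enolate by the primary triflate, run below the temperature at which the aryl ester enolate loses aryloxide, should join the two fragments at C1–C8; the new C1 centre is uncontrolled, which does not matter.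

Step 12
Reactants: 18 1-(2,6-dimethylphenyl) 9-methyl (4R,7E)-7-methoxy-5,5-dimethyl-4,6-bis(3-methylbut-2-en-1-yl)-2-[(2R)-5-methyl-2-(prop-1-en-2-yl)hex-5-en-1-yl]non-7-enedioate
Product: 21 4-methoxy-6,6-dimethyl-5,7-bis(3-methylbut-2-en-1-yl)-1-[(2R)-5-methyl-2-(prop-1-en-2-yl)hex-5-en-1-yl]bicyclo[3.3.1]non-3-ene-2,9-dione (7R; bridgeheads as in the target), via ketene 19 (not isolated), via cyclohexanone 20 (not isolated)
Conditions: LiN(iPr)2 (2.6 equiv), THF, −78 °C, 1 h; then −78 °C to rt; aq. NH4Cl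
Reagents that add atoms: none
Why: LiN(iPr)2 removes C1–H (aryl ester enolate) and C5–H (γ-deprotonation of the (E)-3-methoxy-enoate, cis to the ester carbonyl); on warming the ester enolate loses 2,6-dimethylphenoxide (E1cB) to give ketene 19, whose carbon C9 is attacked by the dienolate γ-carbon C5 to give the C1 enolate of cyclohexanone 20, and this enolate acylates the C2 ester (Dieckmann) with loss of methoxide. The closest known reactions are the capture by carbanions of ketenes released from aryl ester enolates, the γ-acylation of 3-alkoxy-enoate dienolates and the Dieckmann condensation, so that the whole is a formal intramolecular [4+2] union of a ketene with a dioxygenated diene. Ring A closes in a 6-(enolexo)-exo mode at the ketene carbon and ring B in a 6-(enolendo)-exo-trig mode. C5 is set in the first closure: in a chair-like transition state with the C7 prenyl group equatorial, the bulky chelated dienolate arm should sit pseudo-equatorial (anti to C6–C7) and the slim prenyl CH2 pseudo-axial, so that the arm ends up cis to the C7 prenyl group, and C1 is then fixed by the geometric need for a cis-1,3 bridge. The step needs γ- over α-deprotonation of the enoate (helped by the E geometry), C- over O-acylation in the second closure (the O-acyl enol lactone can revert under LiOMe, the C-acyl product cannot) and kinetic control, which the poorly nucleophilic aryloxide leaving group and the low temperature should provide. Both C1 and C5 epimers of 18 converge because both centres become trigonal.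

Step 13
Reactants: 22 3,4-diacetoxybenzoic acid
Product: 23 3,4-diacetoxybenzoyl chloride
Conditions: (COCl)2, DMF (cat.), CH2Cl2, 0 °C to rt
Reagents that add atoms: oxalyl chloride, O=C(Cl)C(Cl)=O
Why: Acid chloride formation through the Vilsmeier-type chloroiminium catalyst; the aryl acetates are inert.

Step 14
Reactants: 21 4-methoxy-6,6-dimethyl-5,7-bis(3-methylbut-2-en-1-yl)-1-[(2R)-5-methyl-2-(prop-1-en-2-yl)hex-5-en-1-yl]bicyclo[3.3.1]non-3-ene-2,9-dione; 23 3,4-diacetoxybenzoyl chloride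
Product: 24 3-(3,4-diacetoxybenzoyl)-4-methoxy-6,6-dimethyl-5,7-bis(3-methylbut-2-en-1-yl)-1-[(2R)-5-methyl-2-(prop-1-en-2-yl)hex-5-en-1-yl]bicyclo[3.3.1]non-3-ene-2,9-dione
Conditions: lithium 2,2,6,6-tetramethylpiperidide (from the amine and n-BuLi, 1.2 equiv), THF, −78 °C; then 23, −78 °C
Reagents that add atoms: none
Why: Vinylic lithiation at C3 of the vinylogous ester (between C2=O and C4–OMe) followed by C-acylation, as used for C3 acylation of bicyclic O-methyl triones; the acid chloride should react far faster than the aryl acetates.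

Step 15
Reactants: 24 3-(3,4-diacetoxybenzoyl)-4-methoxy-6,6-dimethyl-5,7-bis(3-methylbut-2-en-1-yl)-1-[(2R)-5-methyl-2-(prop-1-en-2-yl)hex-5-en-1-yl]bicyclo[3.3.1]non-3-ene-2,9-dione
Product: 26 CNP0139652.2 (target), via catechol enol ether 25 (not isolated)
Conditions: LiOH, 1,4-dioxane/H2O (degassed, argon), 90 °C; then dilute aq. HCl to pH 3–4 at 0 °C
Reagents that add atoms: lithium hydroxide, [Li+].[OH-]
Why: Saponification of the aryl acetates and addition–elimination of hydroxide at C4 of the doubly activated β-methoxy enone should free the catechol and the enolised triketone in one operation; no stereocentre is touched and strong acid is avoided because of the acid-labile alkenes.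

Compound list
1 | (4R)-limonene 1,2-oxide [(4R)-1-methyl-4-(prop-1-en-2-yl)-7-oxabicyclo[4.1.0]heptane, cis/trans mixture] | CC12OC1C[C@@H](CC2)C(C)=C | starting material
2 | (4R)-1-methyl-4-(prop-1-en-2-yl)cyclohexane-1,2-diol | CC1(O)CC[C@H](CC1O)C(C)=C | intermediate (not isolated)
3 | (3R)-6-oxo-3-(prop-1-en-2-yl)heptanal | CC(=O)CC[C@H](CC=O)C(C)=C | intermediate
4 | (5R)-8-methoxy-5-(prop-1-en-2-yl)oct-7-en-2-one (E/Z) | CC(=O)CC[C@H](CC=COC)C(C)=C | intermediate (not isolated)
5 | (4R)-1-methoxy-7-methyl-4-(prop-1-en-2-yl)octa-1,7-diene (E/Z) | C=C(C)CC[C@H](CC=COC)C(C)=C | intermediate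
6 | (4R)-7-methyl-4-(prop-1-en-2-yl)oct-7-enal | C=C(C)CC[C@H](CCC=O)C(C)=C | intermediate (not isolated)
7 | (4R)-7-methyl-4-(prop-1-en-2-yl)oct-7-enoic acid | C=C(C)CC[C@H](CCC(=O)O)C(C)=C | intermediate
8 | 2,6-dimethylphenyl (4R)-7-methyl-4-(prop-1-en-2-yl)oct-7-enoate | C=C(C)CC[C@H](CCC(=O)Oc1c(C)cccc1C)C(C)=C | intermediate
9 | 3,3-dimethylglutaric anhydride | CC1(C)CC(=O)OC(=O)C1 | starting material
10 | (S)-4-benzyl-1,3-oxazolidin-2-one | O=C1N[C@@H](Cc2ccccc2)CO1 | starting material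
11 | 5-[(4S)-4-benzyl-2-oxo-1,3-oxazolidin-3-yl]-3,3-dimethyl-5-oxopentanoic acid | O=C1OC[C@H](Cc2ccccc2)N1C(=O)CC(C)(C)CC(=O)O | intermediate
12 | (4S)-4-benzyl-3-[5-(1H-imidazol-1-yl)-3,3-dimethyl-5-oxopentanoyl]-1,3-oxazolidin-2-one | O=C1OC[C@H](Cc2ccccc2)N1C(=O)CC(C)(C)CC(=O)n1ccnc1 | intermediate (not isolated)
13 | methyl 7-[(4S)-4-benzyl-2-oxo-1,3-oxazolidin-3-yl]-5,5-dimethyl-3,7-dioxoheptanoate | O=C1OC[C@H](Cc2ccccc2)N1C(=O)CC(C)(C)CC(=O)CC(=O)OC | intermediate
14 | methyl (2E)-7-[(4S)-4-benzyl-2-oxo-1,3-oxazolidin-3-yl]-3-methoxy-5,5-dimethyl-7-oxohept-2-enoate | O=C1OC[C@H](Cc2ccccc2)N1C(=O)CC(C)(C)C/C(OC)=C\C(=O)OC | intermediate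
15 | methyl (2E,6S)-7-[(4S)-4-benzyl-2-oxo-1,3-oxazolidin-3-yl]-3-methoxy-5,5-dimethyl-4,6-bis(3-methylbut-2-en-1-yl)-7-oxohept-2-enoate (C4 epimers) | O=C1OC[C@H](Cc2ccccc2)N1C(=O)[C@@H](CC=C(C)C)C(C)(C)C(CC=C(C)C)/C(OC)=C\C(=O)OC | intermediate
16 | methyl (2E,6S)-7-hydroxy-3-methoxy-5,5-dimethyl-4,6-bis(3-methylbut-2-en-1-yl)hept-2-enoate (C4 epimers) | OC[C@@H](CC=C(C)C)C(C)(C)C(CC=C(C)C)/C(OC)=C\C(=O)OC | intermediate
17 | methyl (2E,6S)-3-methoxy-5,5-dimethyl-4,6-bis(3-methylbut-2-en-1-yl)-7-{[(trifluoromethyl)sulfonyl]oxy}hept-2-enoate (C4 epimers) | O=S(=O)(OC[C@@H](CC=C(C)C)C(C)(C)C(CC=C(C)C)/C(OC)=C\C(=O)OC)C(F)(F)F | intermediate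
18 | 1-(2,6-dimethylphenyl) 9-methyl (4R,7E)-7-methoxy-5,5-dimethyl-4,6-bis(3-methylbut-2-en-1-yl)-2-[(2R)-5-methyl-2-(prop-1-en-2-yl)hex-5-en-1-yl]non-7-enedioate (C2 and C6 epimers) | Cc1cccc(C)c1OC(=O)C(C[C@@H](CCC(C)=C)C(C)=C)C[C@@H](CC=C(C)C)C(C)(C)C(CC=C(C)C)/C(OC)=C\C(=O)OC | intermediate
19 | ketene from 18 by loss of 2,6-dimethylphenol (drawn neutral; present as its C5 lithium dienolate) | O=C=C(C[C@@H](CCC(C)=C)C(C)=C)C[C@@H](CC=C(C)C)C(C)(C)C(CC=C(C)C)/C(OC)=C\C(=O)OC | intermediate (not isolated)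
20 | methyl (2E)-3-methoxy-3-{2,2-dimethyl-1,3-bis(3-methylbut-2-en-1-yl)-5-[(2R)-5-methyl-2-(prop-1-en-2-yl)hex-5-en-1-yl]-6-oxocyclohexyl}prop-2-enoate (enoate arm cis to the C7 prenyl group; drawn neutral; present as its C1 lithium enolate) | O=C1C(C[C@@H](CCC(C)=C)C(C)=C)C[C@@H](CC=C(C)C)C(C)(C)[C@@]1(CC=C(C)C)/C(OC)=C\C(=O)OC | intermediate (not isolated)
21 | 4-methoxy-6,6-dimethyl-5,7-bis(3-methylbut-2-en-1-yl)-1-[(2R)-5-methyl-2-(prop-1-en-2-yl)hex-5-en-1-yl]bicyclo[3.3.1]non-3-ene-2,9-dione (7R; C7 prenyl syn to the C2–C4 bridge) | C=C(C)CC[C@H](C[C@@]12C[C@@H](CC=C(C)C)C(C)(C)[C@@](CC=C(C)C)(C(OC)=CC1=O)C2=O)C(C)=C | intermediate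
22 | 3,4-diacetoxybenzoic acid | CC(=O)Oc1ccc(cc1OC(C)=O)C(=O)O | starting material
23 | 3,4-diacetoxybenzoyl chloride | CC(=O)Oc1ccc(cc1OC(C)=O)C(Cl)=O | intermediate
24 | 3-(3,4-diacetoxybenzoyl) derivative of 21 | C=C(C)CC[C@H](C[C@@]12C[C@@H](CC=C(C)C)C(C)(C)[C@@](CC=C(C)C)(C(OC)=C(C(=O)c3ccc(OC(C)=O)c(OC(C)=O)c3)C1=O)C2=O)C(C)=C | intermediate
25 | 3-(3,4-dihydroxybenzoyl) derivative of 21 (methyl enol ether still in place) | C=C(C)CC[C@H](C[C@@]12C[C@@H](CC=C(C)C)C(C)(C)[C@@](CC=C(C)C)(C(OC)=C(C(=O)c3ccc(O)c(O)c3)C1=O)C2=O)C(C)=C | intermediate (not isolated)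
26 | CNP0139652.2: 3-(3,4-dihydroxybenzoyl)-2-hydroxy-6,6-dimethyl-5,7-bis(3-methylbut-2-en-1-yl)-1-[(2R)-5-methyl-2-(prop-1-en-2-yl)hex-5-en-1-yl]bicyclo[3.3.1]non-2-ene-4,9-dione (route numbering; 7R) | C=C(C)CC[C@H](C[C@@]12C[C@@H](CC=C(C)C)C(C)(C)[C@@](CC=C(C)C)(C(=O)C(C(=O)c3ccc(O)c(O)c3)=C1O)C2=O)C(=C)C | target

Total step count: 15. Longest linear sequence: 10 steps (9 → 11 → 13 → 14 → 15 → 16 → 17 → 18 → 21 → 24 → 26; steps 5–12, 14 and 15).

Steps most likely to fail

Step 12. The hindered C5 methine may be deprotonated incompletely, so that the ketene is consumed by diisopropylamine, or ring A may close with the dienolate arm trans to the C7 prenyl group, which would lead to a diastereomeric bicycle. The fallback sets out from 14 and comes back at 20 and then 21. It leaves the C5 prenyl group out until ring A exists, so that C5 is alkylated on a cyclohexanone anti to the C7 substituent by known chemistry. Enoate imide 14 is alkylated at C7 only (NaN(SiMe3)2, 1.05 equiv; prenyl bromide) to give the mono-prenyl imide F1. LiBH4 then gives the mono-prenyl alcohol F2, and Tf2O with 2,6-lutidine gives the mono-prenyl triflate F3. Alkylation of the lithium enolate of 8 with F3 gives the diester without the C5 prenyl group F4. LiN(iPr)2 (2.5 equiv, −78 °C to 0 °C) should now close ring A only, because the C5 methylene is deprotonated easily and the product is held as its stabilised C5 enolate; quenching gives the C5-unsubstituted cyclohexanone F5. Tsuji–Trost allylation (prenyl methyl carbonate, Pd(PPh3)4, THF) should place the prenyl group on C5 anti to the C7 prenyl group and give 20 as an isolated compound. KN(SiMe3)2 in THF (−78 °C to 0 °C) then effects the Dieckmann closure to 21.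

Step 11. Substitution at the β-branched C8 may be so slow that the aryl ester enolate decays to its ketene or is quenched by proton transfer from C5–H of 17. The fallback sets out from 16 and 8 and comes back at 18; it replaces alkylation by olefination and conjugate reduction. Dess–Martin periodinane oxidises 16 to the aldehyde F6. Ester 8 is C-phosphorylated (LiN(iPr)2, 2 equiv; ClP(O)(OEt)2) to the α-phosphono ester F7. A Horner–Wadsworth–Emmons reaction (NaH, THF, 0 °C to rt) gives the trisubstituted enoate F8. Conjugate reduction with [(Ph3P)CuH]6 in toluene should saturate only the C1=C8 double bond, since the isolated alkenes and the push-pull 3-methoxy-enoate are inert, and gives 18.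

Step 8. The dienolate may be alkylated at C3 instead of C5, or the second alkylation may stall next to the quaternary carbon. The fallback sets out from 11 and comes back at 16; it prenylates C5 as a lactone enolate, where the position is unambiguous. Imide acid 11 is alkylated as its carboxylate (NaN(SiMe3)2, 2.1 equiv; prenyl bromide) to the C7-prenyl imide acid F9. LiBH4 and acidic work-up give the lactone F10, and LiN(iPr)2 with prenyl bromide gives the diprenyl lactone F11. Opening with the lithium enolate of methyl acetate and silylation of the freed alcohol (TBDPSCl, imidazole) gives the silyl ether keto ester F12. HC(OMe)3, MeOH and PPTS give the silyl ether enol ether F13, and Bu4NF gives 16.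

Further compounds
F1 | step 12 | methyl (2E,6S)-7-[(4S)-4-benzyl-2-oxo-1,3-oxazolidin-3-yl]-3-methoxy-5,5-dimethyl-6-(3-methylbut-2-en-1-yl)-7-oxohept-2-enoate | O=C1OC[C@H](Cc2ccccc2)N1C(=O)[C@@H](CC=C(C)C)C(C)(C)C/C(OC)=C\C(=O)OC
F2 | step 12 | methyl (2E,6S)-7-hydroxy-3-methoxy-5,5-dimethyl-6-(3-methylbut-2-en-1-yl)hept-2-enoate | OC[C@@H](CC=C(C)C)C(C)(C)C/C(OC)=C\C(=O)OC
F3 | step 12 | methyl (2E,6S)-3-methoxy-5,5-dimethyl-6-(3-methylbut-2-en-1-yl)-7-{[(trifluoromethyl)sulfonyl]oxy}hept-2-enoate | O=S(=O)(OC[C@@H](CC=C(C)C)C(C)(C)C/C(OC)=C\C(=O)OC)C(F)(F)F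
F4 | step 12 | 1-(2,6-dimethylphenyl) 9-methyl (4R,7E)-7-methoxy-5,5-dimethyl-4-(3-methylbut-2-en-1-yl)-2-[(2R)-5-methyl-2-(prop-1-en-2-yl)hex-5-en-1-yl]non-7-enedioate (C2 epimers) | Cc1cccc(C)c1OC(=O)C(C[C@@H](CCC(C)=C)C(C)=C)C[C@@H](CC=C(C)C)C(C)(C)C/C(OC)=C\C(=O)OC
F5 | step 12 | methyl (2E)-3-methoxy-3-{2,2-dimethyl-3-(3-methylbut-2-en-1-yl)-5-[(2R)-5-methyl-2-(prop-1-en-2-yl)hex-5-en-1-yl]-6-oxocyclohexyl}prop-2-enoate (prenyl-bearing ring carbon as in 17) | O=C1C(C[C@@H](CCC(C)=C)C(C)=C)C[C@@H](CC=C(C)C)C(C)(C)C1/C(OC)=C\C(=O)OC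
F6 | step 11 | methyl (2E,6S)-3-methoxy-5,5-dimethyl-4,6-bis(3-methylbut-2-en-1-yl)-7-oxohept-2-enoate (C4 epimers) | O=C[C@@H](CC=C(C)C)C(C)(C)C(CC=C(C)C)/C(OC)=C\C(=O)OC
F7 | step 11 | 2,6-dimethylphenyl (4R)-2-(diethoxyphosphoryl)-7-methyl-4-(prop-1-en-2-yl)oct-7-enoate (C2 epimers) | CCOP(=O)(OCC)C(C[C@@H](CCC(C)=C)C(C)=C)C(=O)Oc1c(C)cccc1C
F8 | step 11 | 1-(2,6-dimethylphenyl) 9-methyl (7E)-7-methoxy-5,5-dimethyl-4,6-bis(3-methylbut-2-en-1-yl)-2-[(2R)-5-methyl-2-(prop-1-en-2-yl)hex-5-en-1-yl]nona-2,7-dienedioate (C4 as in 16) | Cc1cccc(C)c1OC(=O)C(C[C@@H](CCC(C)=C)C(C)=C)=C[C@@H](CC=C(C)C)C(C)(C)C(CC=C(C)C)/C(OC)=C\C(=O)OC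
F9 | step 8 | (4S)-5-[(4S)-4-benzyl-2-oxo-1,3-oxazolidin-3-yl]-3,3-dimethyl-4-(3-methylbut-2-en-1-yl)-5-oxopentanoic acid | O=C1OC[C@H](Cc2ccccc2)N1C(=O)[C@@H](CC=C(C)C)C(C)(C)CC(=O)O
F10 | step 8 | (5S)-4,4-dimethyl-5-(3-methylbut-2-en-1-yl)oxan-2-one | O=C1CC(C)(C)[C@H](CC=C(C)C)CO1
F11 | step 8 | (5S)-4,4-dimethyl-3,5-bis(3-methylbut-2-en-1-yl)oxan-2-one (C3 epimers) | O=C1C(CC=C(C)C)C(C)(C)[C@H](CC=C(C)C)CO1
F12 | step 8 | methyl (6S)-7-[(tert-butyldiphenylsilyl)oxy]-5,5-dimethyl-4,6-bis(3-methylbut-2-en-1-yl)-3-oxoheptanoate (C4 epimers) | CC(C)(C)[Si](c1ccccc1)(c1ccccc1)OC[C@@H](CC=C(C)C)C(C)(C)C(CC=C(C)C)C(=O)CC(=O)OC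
F13 | step 8 | methyl (2E,6S)-7-[(tert-butyldiphenylsilyl)oxy]-3-methoxy-5,5-dimethyl-4,6-bis(3-methylbut-2-en-1-yl)hept-2-enoate (C4 epimers) | CC(C)(C)[Si](c1ccccc1)(c1ccccc1)OC[C@@H](CC=C(C)C)C(C)(C)C(CC=C(C)C)/C(OC)=C\C(=O)OC
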